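Numbering follows isochroman-1-one. Ring A is the arene C4a–C8a, ring B is the lactone C1–O2–C3–C4–C4a–C8a, and the side chain is C1'–C11' with the ketone at C6'. The target is (3R).
Retrosynthetic cuts, in order: O8–CH3 (put back as a mask), C4–C4a (ring B opens to a 2-bromoalkyl benzoate carrying iodine at C5), ester C1–O2, C4–Br (back to a terminal epoxide C3–C4), and C5'–C6' of the chain.
Enabling feature: C4a is meta to O6 and O8 and ortho to the ester, so Friedel–Crafts closure is not open to it. Its neighbour C5 is para to O8 and ortho to O6 and takes iodine by plain electrophilic substitution. C5–I then has one blocked ortho position (C6–OMe) and one free ortho C–H (C4a–H) next to the tether-bearing C8a, which is the pattern a palladium/norbornene relay needs.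
Forward: the chain is joined by Grignard acylation, the alkene is epoxidised and resolved, the epoxide is opened to the bromohydrin and esterified with the iodo acid. Ring A is bought. Ring B is closed on it with loss of the iodine in the same step, and O8 is unmasked last.
Stereochemistry: C3 comes from the hydrolytic kinetic resolution of the terminal epoxide, and its C–O bond is never broken afterwards.
Key step: step 7

Step 1
Reactants: 1 7-bromohept-1-ene; 2 hexanoyl chloride
Product: 4 tridec-12-en-6-one, via hept-6-enylmagnesium bromide 3 (not isolated)
Conditions: Mg, THF, rt to 40 °C; then 2, Fe(acac)3 (3 mol %), THF, −78 °C to 0 °C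
Reagents that add atoms: magnesium, [Mg] (held only in intermediate 3)
Why: Iron-catalysed acylation of a Grignard reagent by an acid chloride is much faster than addition to the ketone formed, so the reaction should stop at 4, and the terminal alkene is inert.

Step 2
Reactants: 4 tridec-12-en-6-one
Product: 5 rac-1-(oxiran-2-yl)undecan-6-one
Conditions: mCPBA, CH2Cl2, 0 °C to rt
Reagents that add atoms: mCPBA, OOC(=O)c1cccc(Cl)c1
Why: In this Prilezhaev epoxidation the terminal alkene should react faster than the unstrained dialkyl ketone undergoes Baeyer–Villiger oxidation in the absence of added acid.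

Step 3
Reactants: 5 rac-1-(oxiran-2-yl)undecan-6-one
Product: 6 1-[(2R)-oxiran-2-yl]undecan-6-one
Conditions: (R,R)-(salen)Co(OAc) (0.5 mol %; salen = N,N'-bis(3,5-di-tert-butylsalicylidene)cyclohexane-1,2-diaminate), H2O (0.55 equiv), minimal THF, 0 °C to rt; chromatography
Reagents that add atoms: none
Why: In the Jacobsen hydrolytic kinetic resolution this catalyst enantiomer hydrates the (S)-epoxide far faster, so at slightly over half conversion the (R)-epoxide should remain in high enantiomeric purity, which sets C3 of the target.

Step 4
Reactants: 6 1-[(2R)-oxiran-2-yl]undecan-6-one
Product: 7 (12R)-13-bromo-12-hydroxytridecan-6-one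
Conditions: LiBr, AcOH, THF, rt
Reagents that add atoms: lithium bromide, [Li+].[Br-]
Why: Acid-assisted SN2 opening of the terminal epoxide by bromide (halohydrin formation) takes place at the unhindered CH2, so the C–O bond at the stereocenter is untouched, R is retained, and the ketone is inert.

Step 5
Reactants: 8 2,4-dimethoxybenzoic acid
Product: 9 5-iodo-2,4-dimethoxybenzoic acid
Conditions: NIS, CF3CO2H (cat.), MeCN, rt, dark
Reagents that add atoms: N-iodosuccinimide, O=C1CCC(=O)N1I
Why: Electrophilic aromatic iodination should go to C5, which is para to the 2-OMe, ortho to the 4-OMe and less crowded than C3 between the two methoxy groups, whereas C6 is meta to both donors.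

Step 6
Reactants: 7 (12R)-13-bromo-12-hydroxytridecan-6-one; 9 5-iodo-2,4-dimethoxybenzoic acid
Product: 10 (2R)-1-bromo-8-oxotridecan-2-yl 5-iodo-2,4-dimethoxybenzoate
Conditions: DCC, DMAP (cat.), CH2Cl2, 0 °C to rt
Reagents that add atoms: none
Why: The Steglich esterification acylates the secondary hydroxyl at oxygen, so the configuration is retained, and the primary bromide, aryl iodide and ketone should be inert at room temperature.

Step 7
Reactants: 10 (2R)-1-bromo-8-oxotridecan-2-yl 5-iodo-2,4-dimethoxybenzoate
Product: 11 (3R)-6,8-dimethoxy-3-(6-oxoundecyl)isochroman-1-one
Conditions: Pd(OAc)2 (10 mol %), P(2-furyl)3 (22 mol %), norbornene (2 equiv), Cs2CO3 (3 equiv), i-PrOH (5 equiv), toluene (0.01 M), 100 °C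
Reagents that add atoms: none
Why: Zerovalent palladium inserts into C5–I, norbornene carbopalladates, and the metal cleaves the only free ortho C–H (C4a–H, since C6 carries OMe) to give the aryl–norbornyl palladacycle of divalent palladium; the tethered primary C4–Br adds to it in SN2 fashion and reductive elimination from tetravalent palladium forms C4–C4a. Ring B closes in a 6-exo-tet sense (bromide leaves outside the new ring) through a seven-membered palladacycle that holds C4a, C8a, C1, O2, C3 and C4. With both positions ortho to C5 now filled, norbornene is expelled by β-carbon elimination and the C5–Pd bond is exchanged for C5–H by isopropoxide binding, β-hydride elimination (acetone) and C–H reductive elimination, so the iodine helper leaves in the same operation. The closest known reaction type is the Catellani reaction in its ring-forming variant with a tethered alkyl halide, joined to ipso hydride termination. No stereocenter is formed: substitution takes place at the CH2 carbon C4, and the C3–O and C3–H bonds are spectators, so the R configuration is carried over. The step needs ring closure to beat chain-forming alkylation, early reduction of C5–I and ester-assisted ionisation of the bromide; high dilution, excess norbornene with little i-PrOH, and a non-polar solvent with an insoluble carbonate base should secure this, and that base is too weak to bring the C6' ketone into α-arylation.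

Step 8
Reactants: 11 (3R)-6,8-dimethoxy-3-(6-oxoundecyl)isochroman-1-one
Product: 12 (3R)-8-hydroxy-6-methoxy-3-(6-oxoundecyl)isochroman-1-one (target)
Conditions: BCl3 (2.5 equiv), CH2Cl2, −78 °C to 0 °C; then H2O
Reagents that add atoms: none
Why: In this chelation-controlled aryl methyl ether cleavage boron binds between the lactone C1=O and O8 in a six-membered chelate, so chloride should remove only the O8 methyl, while the O6 methyl, the ketone and C3 are left alone.

Compound list
1 | 7-bromohept-1-ene | C=CCCCCCBr | starting material
2 | hexanoyl chloride | CCCCCC(=O)Cl | starting material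
3 | hept-6-enylmagnesium bromide | C=CCCCCC[Mg]Br | intermediate
4 | tridec-12-en-6-one | CCCCCC(=O)CCCCCC=C | intermediate
5 | rac-1-(oxiran-2-yl)undecan-6-one | CCCCCC(=O)CCCCCC1CO1 | intermediate
6 | 1-[(2R)-oxiran-2-yl]undecan-6-one | CCCCCC(=O)CCCCC[C@@H]1CO1 | intermediate
7 | (12R)-13-bromo-12-hydroxytridecan-6-one | CCCCCC(=O)CCCCC[C@@H](O)CBr | intermediate
8 | 2,4-dimethoxybenzoic acid | COc1ccc(C(=O)O)c(OC)c1 | starting material
9 | 5-iodo-2,4-dimethoxybenzoic acid | COc1cc(OC)c(C(=O)O)cc1I | intermediate
10 | (2R)-1-bromo-8-oxotridecan-2-yl 5-iodo-2,4-dimethoxybenzoate | CCCCCC(=O)CCCCC[C@H](CBr)OC(=O)c1cc(I)c(OC)cc1OC | intermediate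
11 | (3R)-6,8-dimethoxy-3-(6-oxoundecyl)isochroman-1-one | CCCCCC(=O)CCCCC[C@@H]1Cc2cc(OC)cc(OC)c2C(=O)O1 | intermediate
12 | (3R)-8-hydroxy-6-methoxy-3-(6-oxoundecyl)isochroman-1-one | CCCCCC(=O)CCCCC[C@@H]1Cc2cc(OC)cc(O)c2C(=O)O1 | target

Total step count: 8. Longest linear sequence: 7 steps (steps 1, 2, 3, 4, 6, 7, 8).

Steps most likely to fail

Step 7. Several processes could divert the step:
- The C5–I bond may be reduced before the norbornene relay starts.
- The ester may be slow to adopt the rotamer that brings C4 to the metal, so alkylation between molecules takes over.
- The bromide may ionise with participation of the electron-rich aroyl group, which would shift the acyl group and erode C3.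

The fallback gives up the tether and the iodine and uses the carboxylate as directing group. It sets out from 8 and 6. Pd(OAc)2 (cat.), N-acetyl-L-tert-leucine and KOAc in (CF3)2CHOH at 75 °C should palladate the only C–H ortho to the carboxylate. The aryl–palladium species should then open the epoxide at its terminal carbon with retention at C3. This gives 2-[(2R)-2-hydroxy-8-oxotridecyl]-4,6-dimethoxybenzoic acid F1, which should lactonise in the flask. The fallback comes back to the route at 11.

Step 6. Acyl transfer from an electron-rich, ortho-substituted acid to a hindered secondary alcohol may be slow enough for rearrangement of the activated acid to an N-acylurea. The amine base may also reclose the bromohydrin to the epoxide. The fallback avoids the free bromohydrin altogether and sets out from 9 and 6. Acid 9 is turned with (COBr)2 and catalytic DMF in CH2Cl2 into 5-iodo-2,4-dimethoxybenzoyl bromide F2. With Bu4NBr (cat.) in CH2Cl2, F2 should open epoxide 6 directly, bromide going to the terminal carbon and the acyl group to oxygen, with retention at C3. The fallback comes back to the route at 10.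

Step 8. Discrimination between the two methyl ethers may be incomplete, so that the O6 methyl is lost as well. The fallback does not rely on selective cleavage and sets out from 11. Excess BBr3 in CH2Cl2 (−78 °C to rt) should remove both methyl groups to give (3R)-6,8-dihydroxy-3-(6-oxoundecyl)isochroman-1-one F3. One equivalent of MeI with K2CO3 in acetone should then methylate only O6–H, because O8–H is held in a hydrogen bond to the lactone carbonyl. The fallback comes back to the route at 12.

Further compounds
F1 | step 7 | 2-[(2R)-2-hydroxy-8-oxotridecyl]-4,6-dimethoxybenzoic acid | CCCCCC(=O)CCCCC[C@@H](O)Cc1cc(OC)cc(OC)c1C(=O)O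
F2 | step 6 | 5-iodo-2,4-dimethoxybenzoyl bromide | COc1cc(OC)c(C(=O)Br)cc1I
F3 | step 8 | (3R)-6,8-dihydroxy-3-(6-oxoundecyl)isochroman-1-one | CCCCCC(=O)CCCCC[C@@H]1Cc2cc(O)cc(O)c2C(=O)O1
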